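Compound numbers used throughout: 1 3-bromophenol, 2 1-bromo-3-iodobenzene, 3 bis(3-bromophenyl) ether, 4 8-bromooct-1-ene, 5 oct-7-en-1-ylzinc bromide, 6 bis[3-(oct-7-en-1-yl)phenyl] ether, 7 macrocyclic alkene, 8 oxygen-free saturated macrocycle, 9 its bis(pinacol boronate), 10 symmetric diphenol, 11 mono-quinone, 12 target.

## Analysis of the target

The target is a 21-membered meta,meta-bridged diphenyl ether. The large ring runs through C3, C4 and C5 of ring A, the ether oxygen, C1, C6 and C5 of ring B and an unbranched chain of fourteen methylene groups. It has no stereocentre and, at this ring size, no stable planar chirality, so there is no stereochemical problem. Ring A is a phenol (OH at C1) with the chain at C3 and the ether oxygen at C5, all mutually meta. Ring B carries the ether oxygen at C1, hydroxyls at C3 and C6 and the chain at C5, so it is a hydroquinone whose C6 hydroxyl is flanked by ether oxygen and chain. The sensitive function is this electron-rich hydroquinone, which air oxidises to the quinone; the diaryl ether, the chain and the ring A phenol are robust. The difficulties are the macrocyclisation, the placing of oxygen meta to both substituents of each ring (where substitution directed by the ether oxygen does not go), and the distinction between two rings that differ only in the C6 hydroxyl of ring B. The strategy rests on two facts. Without the C6 hydroxyl the molecule is a twofold-symmetric diphenol, and its hydroxyl carbons, ring A C1 and ring B C3, are the positions that in the oxygen-free bridged diphenyl ether carry the only C–H bond of each ring with no ortho substituent. The ring B C6 oxygen lies para to the C3 hydroxyl and can therefore be added last by para oxidation of a phenol.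

## Retrosynthetic reasoning

**12 to 11 (redox adjustment).** No bond is cut. The hydroquinone of ring B is stored as the para-quinone 11 until the last step. The final operation is then a mild two-electron reduction to which nothing else in the molecule responds, and the air-sensitive function exists only at the end.

**11 to 10 (ring B C6–O).** The C6 oxygen of 11 is para to the C3 oxygen. Removing it gives 10, in which ring B is a 3,5-disubstituted phenol with a free para position. The cut is made here because this oxygen is the only feature that separates ring B from ring A; without it 10 is symmetric and everything earlier can be done on both rings at once. The forward reaction is a para-selective phenol-to-quinone oxidation that has to stop after one of two equivalent rings.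

**10 to 8 through 9 (ring A C1–O and ring B C3–O).** Both phenolic C–O bonds are cut together, back to C–B in 9 and to C–H in 8. These carbons are meta to the ether oxygen and to the chain, which is out of reach of electrophilic substitution and of ortho-metalation. The alternative would be to carry both oxygens as protected resorcinol-type building blocks through the whole sequence. In 8 these two C–H bonds are the only ones with no ortho neighbour, so a sterically governed C–H borylation can find them. The gain is a route without protecting groups, from monosubstituted commodity arenes, with the macrocycle made on a non-polar hydrocarbon ether. The forward reaction must borylate twice, once per ring, at one site each, and then turn C–B into C–O.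

**8 to 7 to 6 (the macrocycle).** The ring is opened in the middle of the bridge, between C7 and C8 of the tetradecane chain. This is the symmetry point, remote from both arenes, and it gives two identical eight-carbon arms with terminal vinyl groups. The forward sequence is ring-closing metathesis, which expels the two terminal carbons, and then saturation of the new alkene. Opening at the diaryl ether instead would need an unsymmetrical seco compound with a stepwise-built fourteen-carbon chain.

**6 to 3 and 4 through 5 (two aryl–C(sp3) bonds).** Both rings of 6 are the same, so the two arms are attached in one double cross-coupling of dibromide 3 with zinc reagent 5, made from 4. The terminal alkene must survive the coupling.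

**3 to 1 and 2 (diaryl ether C–O).** The ether bond is cut to phenol 1 and dihalide 2. The forward coupling has to use the iodide of 2 and leave all three bromides alone.

## Alternatives that were turned down

**Alternative 1:** Ring A is taken apart across C1–C6 and C4–C5. Cyclobutenone A1 supplies C1 to C4 with one arm, and aryl ethynyl ether A2, built on ring B, supplies C5 and C6. On heating, A1 opens to a vinylketene, which adds [2+2] to the electron-rich alkyne of A2; the new cyclobutenone opens again and closes by 6π electrocyclisation to the phenol A3. Ring-closing metathesis, hydrogenation and cleavage of the two methyl ethers would follow.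
- In favour: the 1,3,5-pattern of ring A is fixed by the mechanism. Ring B arrives with both hydroquinone oxygens in place, so no statistical step and no quinone are needed.
- Against: A2 is an ynol ether on a hindered, electron-rich phenol and is labile to acid and heat. A1 needs a ketene cycloaddition to an alkyne in the presence of, or before introduction of, the terminal alkene. The parent phenol of A2 is itself a multi-step target. The total is roughly twice the length of the chosen route.
- Comparison: this alternative is stronger on the differentiation of the two rings and on the endgame. The chosen strategy offers seven steps from three commodity compounds and no sensitive intermediate before the last two steps.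

**Alternative 2:** The ring A C5–O bond is cut, with ring A held at the cyclohexenone oxidation level. The seco compound A4 carries a 3-chlorocyclohexenone and the ring B phenol at the two ends of the chain. Under a carbonate base at high dilution the phenoxide adds to the chloro-enone and expels chloride, giving the macrocyclic vinylogous ester A5. Dehydrogenation to the ring A phenol and ether cleavage would finish the synthesis.
- In favour: the macrocycle closes by a mild, metal-free addition–elimination. The oxygen pattern of ring A comes from a 1,3-dione and is as secure as in the chosen route. Ring B is fully oxygenated from the start.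
- Against: A4 is a long linear assembly with the chain built between two different termini. The nucleophile is a phenoxide flanked by a methoxy group attacking a β-carbon through a 21-membered transition state. A stereocentre is made only to be destroyed. The aromatisation must be done beside an electron-rich dimethoxyarene.
- Comparison: it equals the chosen strategy on regiochemical certainty and beats it on ring differentiation. The chosen strategy offers a symmetric, short assembly and a ring closure between two unfunctionalised arms.

**Alternative 3:** Ring B is cut across C3–C4, C5–C6 and C6–C1. The precursor A6 is a chromium pentacarbonyl methoxycarbene complex whose β-aryloxyvinyl group hangs on ring A and whose chain ends in a terminal alkyne. Heating at high dilution inserts the alkyne and one carbonyl ligand and closes ring B and the macrocycle together, giving A7 with a free C6 phenol. Cleavage of two methyl ethers would give the target.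
- In favour: one step makes the most oxidised ring and the macrocycle, with the three ring B oxygens differentiated. The usual regiochemistry of a terminal alkyne places the chain next to the new phenol, as required. No late oxidation is needed.
- Against: A6 is a sensitive, stoichiometric chromium complex at the end of a long linear sequence. Heteroatom-substituted vinylcarbenes have competing paths (five-membered ring formation, loss of the aryloxy group). The chromium must be removed without oxidising the new 4-methoxyphenol.
- Comparison: it is more convergent in its key step and avoids the statistical oxidation. The chosen strategy offers catalytic steps throughout, far fewer operations and no organometallic reagent that must be carried stoichiometrically.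

Key step: step 5

Remark: ring-closing metathesis should give 7 as a mixture of E and Z isomers. Both give the same alkane 8, so the geometry is left open and the SMILES of 7 carries no double-bond descriptor.

## Route

Step 1
Reactants: 1 3-bromophenol; 2 1-bromo-3-iodobenzene
Product: 3 bis(3-bromophenyl) ether
Conditions: CuI (10 mol%), picolinic acid (20 mol%), K3PO4, DMSO, 80 °C; 2 in excess (1.5 equiv)
Reagents that add atoms: none
Why: Ullmann diaryl ether coupling; the monovalent copper phenoxide inserts into the C–I bond of 2 much faster than into a C–Br bond, so all bromides are kept, and the excess of 2 holds back oligo-ether formation.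

Step 2
Reactants: 3 bis(3-bromophenyl) ether; 4 8-bromooct-1-ene
Product: 6 bis[3-(oct-7-en-1-yl)phenyl] ether, via oct-7-en-1-ylzinc bromide 5 (not isolated)
Conditions: 4 (3 equiv), Zn dust (I2 cat.), LiCl, THF, 50 °C; then 3, Pd(OAc)2 (2 mol%), SPhos (4 mol%), THF, rt to 50 °C
Reagents that add atoms: none
Why: LiCl-assisted zinc insertion into the primary bromide, then twofold Negishi coupling; each aryl bromide adds to zerovalent palladium, and with the bulky biarylphosphine reductive elimination of the primary alkyl outruns β-hydride elimination. The terminal alkene is inert to the zinc reagent and to the catalyst.

Step 3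
Reactants: 6 bis[3-(oct-7-en-1-yl)phenyl] ether
Product: 7 3,3'-(tetradec-7-ene-1,14-diyl)-bridged diphenyl ether (21-membered ring, E/Z mixture)
Conditions: RuCl2(=CHPh)(PCy3)(H2IMes) (second-generation Grubbs catalyst, 5 mol%), 1,4-benzoquinone (10 mol%), CH2Cl2 (1 mM), 40 °C
Reagents that add atoms: none
Why: Ring-closing metathesis of two unhindered terminal alkenes on flexible arms; high dilution favours the strain-free 21-membered ring over acyclic oligomers and loss of ethene drives the reaction. The quinone additive traps ruthenium hydrides that would shift the double bonds and lead to ring-contracted homologues.

Step 4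
Reactants: 7 3,3'-(tetradec-7-ene-1,14-diyl)-bridged diphenyl ether
Product: 8 3,3'-(tetradecane-1,14-diyl)-bridged diphenyl ether
Conditions: H2 (1 atm), 10% Pd on carbon, EtOAc, rt
Reagents that add atoms: none
Why: Heterogeneous hydrogenation of a disubstituted alkene; both alkene isomers converge on one alkane, and the arenes and the diaryl ether are not touched at this pressure.

Step 5
Reactants: 8 3,3'-(tetradecane-1,14-diyl)-bridged diphenyl ether
Product: 10 5,5'-dihydroxy-3,3'-(tetradecane-1,14-diyl)diphenyl ether (symmetric macrocyclic diphenol), via macrocyclic bis(pinacol boronate) 9 (not isolated)
Conditions: B2pin2 (2.2 equiv), [Ir(OMe)(cod)]2 (3 mol%), 4,4'-di-tert-butyl-2,2'-bipyridine (6 mol%), THF, 80 °C; evaporate; then 30% aq. H2O2, NaOH, THF, 0 °C to rt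
Reagents that add atoms: bis(pinacolato)diboron, CC1(C)OB(OC1(C)C)B1OC(C)(C)C(C)(C)O1 (the boron of 9); hydrogen peroxide, OO (the oxygen of 10)
Why: [Ir(OMe)(cod)]2, the bipyridine and B2pin2 form the 16-electron trivalent iridium tris(boryl) complex, which cleaves an aryl C–H bond to a pentavalent iridium aryl hydride, releases the aryl boronate by C–B reductive elimination and is regenerated by B2pin2 or by the pinacolborane formed. The closest known reaction type is the sterically controlled iridium-catalysed borylation of 1,3-disubstituted arenes with one-pot oxidation to 3,5-disubstituted phenols, here run twice in one molecule. The crowded tris(boryl) centre does not reach a C–H bond next to a substituent: in each ring of 8 the C–H between ether oxygen and chain has two ortho neighbours and points into the macrocycle, the next two have the chain or the aryloxy group beside them, and only the C–H meta to both (future ring A C1 and ring B C3) is flanked by two hydrogens and points outward. The two rings are related by the twofold symmetry of 8 and insulated from each other by the saturated bridge, so the second borylation should run like the first, and a ring that already carries one boryl group has no unhindered C–H left, which rules out over-borylation. In the second stage hydroperoxide adds to boron and the aryl group migrates from boron to oxygen, so the C–O bond forms at the carbon that carried boron and the regiochemistry of the borylation passes unchanged into 10. No ring is closed and no stereocentre is formed; the two new skeletal bonds are the C–O bonds at ring A C1 and ring B C3. The selectivity needed is site selectivity within each ring together with complete twofold conversion; the first is secured by the substitution pattern of 8, the second by the excess of B2pin2 and the absence of any group in 8 that binds the catalyst. The benzylic and aliphatic C–H bonds of the bridge are not attacked by this bipyridine catalyst, and the diaryl ether is stable in both stages.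

Step 6
Reactants: 10 5,5'-dihydroxy-3,3'-(tetradecane-1,14-diyl)diphenyl ether
Product: 11 macrocyclic mono-quinone: ring B as 2-aryloxy-6-alkyl-1,4-benzoquinone, ring A still the 3,5-disubstituted phenol
Conditions: (KSO3)2NO (1.5 equiv, added slowly), KH2PO4 buffer (pH about 6), acetone/H2O, 0 °C to rt; recovered 10 recycled
Reagents that add atoms: potassium nitrosodisulfonate, [K+].[K+].[O]N(S(=O)(=O)[O-])S(=O)(=O)[O-]
Why: Teuber oxidation; one nitroxyl radical removes the phenolic hydrogen, a second couples through its oxygen at the para carbon (ring B C6), and loss of imidodisulfonate leaves the para-quinone, para attack being preferred over ortho whenever the para position is free, as in 3-alkoxy-5-alkylphenols. With less than one oxidation equivalent per molecule the second, equivalent ring should be largely spared, and the buffer protects the aryloxy-quinone (a vinylogous ester) from hydrolytic cleavage.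

Step 7
Reactants: 11 macrocyclic mono-quinone
Product: 12 2,5,5'-trihydroxy-3,3'-(tetradecane-1,14-diyl)diphenyl ether (target; ring B C3 and C6 hydroxyls, ring A C1 hydroxyl)
Conditions: Na2S2O4 (excess, aq.), EtOAc/H2O, rt, under argon; degassed solvents in the work-up
Reagents that add atoms: none
Why: Two-electron reduction of a para-quinone to the hydroquinone by dithionite in a two-phase system; phenol, diaryl ether and chain do not react, and exclusion of air keeps the product from re-oxidising.

## Compound list

1 | 3-bromophenol | Oc1cccc(Br)c1 | starting material
2 | 1-bromo-3-iodobenzene | Brc1cccc(I)c1 | starting material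
3 | bis(3-bromophenyl) ether | Brc1cccc(Oc2cccc(Br)c2)c1 | intermediate
4 | 8-bromooct-1-ene | BrCCCCCCC=C | starting material
5 | oct-7-en-1-ylzinc bromide (formed in the flask, not isolated) | C=CCCCCCC[Zn]Br | intermediate
6 | bis[3-(oct-7-en-1-yl)phenyl] ether | C=CCCCCCCc1cccc(Oc2cccc(CCCCCCC=C)c2)c1 | intermediate
7 | 3,3'-(tetradec-7-ene-1,14-diyl)-bridged diphenyl ether (E/Z mixture) | c1cc2cc(c1)Oc1cccc(c1)CCCCCCC=CCCCCCC2 | intermediate
8 | 3,3'-(tetradecane-1,14-diyl)-bridged diphenyl ether | c1cc2cc(c1)Oc1cccc(c1)CCCCCCCCCCCCCC2 | intermediate
9 | 5,5'-bis(4,4,5,5-tetramethyl-1,3,2-dioxaborolan-2-yl)-3,3'-(tetradecane-1,14-diyl)diphenyl ether (formed in the flask, not isolated) | CC1(C)OB(OC1(C)C)c1cc2cc(c1)Oc1cc(cc(c1)CCCCCCCCCCCCCC2)B1OC(C)(C)C(C)(C)O1 | intermediate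
10 | 5,5'-dihydroxy-3,3'-(tetradecane-1,14-diyl)diphenyl ether | Oc1cc2cc(c1)Oc1cc(O)cc(c1)CCCCCCCCCCCCCC2 | intermediate
11 | macrocyclic mono-quinone (ring B 2-aryloxy-6-alkyl-1,4-benzoquinone, ring A phenol) | Oc1cc2cc(c1)OC1=CC(=O)C=C(C1=O)CCCCCCCCCCCCCC2 | intermediate
12 | 2,5,5'-trihydroxy-3,3'-(tetradecane-1,14-diyl)diphenyl ether (CNP0393720.0) | Oc1cc2cc(c1)Oc1cc(O)cc(c1O)CCCCCCCCCCCCCC2 | target

## Step count and risks

Total steps: 7. Longest linear sequence: 7 steps (from 1 or 2 to 12).

**Step 5 (key step).** Site selectivity may erode through borylation of the C–H ortho to the ether oxygen, since an oxygen substituent shields its neighbours less than carbon does. The reaction may also stall after the first ring, giving mixtures that are hard to separate at the phenol stage. The fallback carries both oxygens in from the start instead of installing them on the macrocycle. It sets out from 8-bromooct-1-ene 4 (as zinc reagent 5) and returns at diphenol 10. Commercial 3-bromo-5-methoxyphenol F1 and (3-bromo-5-methoxyphenyl)boronic acid F2 are joined by Chan–Lam coupling (Cu(OAc)2 20 mol%, pyridine, 4 Å sieves, CH2Cl2, air) to bis(3-bromo-5-methoxyphenyl) ether F3. Double Negishi coupling with 5 as in step 2 gives bis[3-methoxy-5-(oct-7-en-1-yl)phenyl] ether F4. Ring-closing metathesis as in step 3 gives the dimethoxy macrocyclic alkene F5, and hydrogenation gives the saturated dimethoxy macrocycle F6. BBr3 in CH2Cl2 then cleaves both methyl ethers, leaves the diaryl ether intact and delivers 10.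

**Step 6.** Oxidation of the second, equivalent ring cannot be fully suppressed, and over-oxidised material is lost. Hydrolytic displacement of the aryloxy group from the quinone would open the macrocycle. The fallback moves the statistical event to a reversible protection. It sets out from 10 and returns at 12, passing 11 by. Alkylation of 10 with a deficit of benzyl bromide (K2CO3, acetone) gives the mono-benzyl ether F7 beside unreacted 10, which is recycled. An excess of (KSO3)2NO can then oxidise only the one free phenol ring, giving the benzyloxy quinone F8. H2 over Pd on carbon reduces the quinone and removes the benzyl group in one operation to give 12.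

**Step 3.** Intermolecular metathesis may compete with ring closure and give oligomers, and ruthenium hydride-mediated double-bond migration before closure would give ring-contracted homologues that cannot be separated from 8 later. The fallback closes the ring by C(sp3)–C(sp2) coupling, with no alkene present at the closure. It sets out from 3, returns at 8 and replaces steps 2 to 4. Tetradeca-1,13-diene F9 is hydroborated at both ends with 9-borabicyclo[3.3.1]nonane to 1,14-bis(9-borabicyclo[3.3.1]nonan-9-yl)tetradecane F10. F10 and 3 are added slowly to PdCl2(dppf) and Cs2CO3 in THF/DMF/H2O at 60 °C. The first B-alkyl Suzuki–Miyaura coupling is intermolecular and the second closes the 21-membered ring, a cyclocoupling of the Kumada type run with boron. Oligomerisation remains its own risk.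

**Step 2.** β-Hydride elimination and re-insertion at the alkylpalladium stage would give branched or reduced arenes, and incomplete zinc insertion would leave mono-coupled bromide. The fallback reverses the polarity. It sets out from 3 (with 4 as the electrophile) and returns at 6. Mg turnings with LiCl in THF convert 3 into bis[3-(bromomagnesio)phenyl] ether F11, which is coupled with 4 under FeCl3 (5 mol%) and TMEDA in THF at 0 °C. This is an iron-catalysed aryl–alkyl coupling in which no alkylpalladium species occurs.

**Step 1.** Activation of C–Br bonds of 1 or of 3 beside the C–I bond of 2 would give oligomeric ethers. The fallback uses an oxidative coupling that does not touch aryl halides. It sets out from 1 and returns at 3. Compound 1 and (3-bromophenyl)boronic acid F12 are coupled by the Chan–Lam reaction (Cu(OAc)2 20 mol%, pyridine, 4 Å sieves, CH2Cl2, air, rt).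

## Further compounds

F1 | step 5 | 3-bromo-5-methoxyphenol | COc1cc(O)cc(Br)c1
F2 | step 5 | (3-bromo-5-methoxyphenyl)boronic acid | COc1cc(Br)cc(c1)B(O)O
F3 | step 5 | bis(3-bromo-5-methoxyphenyl) ether | COc1cc(Br)cc(Oc2cc(OC)cc(Br)c2)c1
F4 | step 5 | bis[3-methoxy-5-(oct-7-en-1-yl)phenyl] ether | COc1cc(CCCCCCC=C)cc(Oc2cc(OC)cc(CCCCCCC=C)c2)c1
F5 | step 5 | 5,5'-dimethoxy-3,3'-(tetradec-7-ene-1,14-diyl)-bridged diphenyl ether (E/Z mixture) | COc1cc2cc(c1)Oc1cc(OC)cc(c1)CCCCCCC=CCCCCCC2
F6 | step 5 | 5,5'-dimethoxy-3,3'-(tetradecane-1,14-diyl)-bridged diphenyl ether | COc1cc2cc(c1)Oc1cc(OC)cc(c1)CCCCCCCCCCCCCC2
F7 | step 6 | 5-benzyloxy-5'-hydroxy-3,3'-(tetradecane-1,14-diyl)diphenyl ether | Oc1cc2cc(c1)Oc1cc(OCc3ccccc3)cc(c1)CCCCCCCCCCCCCC2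
F8 | step 6 | macrocyclic quinone benzyl ether (ring B 2-aryloxy-6-alkyl-1,4-benzoquinone, ring A benzyl ether) | c1ccccc1COc1cc2cc(c1)OC1=CC(=O)C=C(C1=O)CCCCCCCCCCCCCC2
F9 | step 3 | tetradeca-1,13-diene | C=CCCCCCCCCCCCC=C
F10 | step 3 | 1,14-bis(9-borabicyclo[3.3.1]nonan-9-yl)tetradecane | C1CCC2CCCC1B2CCCCCCCCCCCCCCB1C2CCCC1CCC2
F11 | step 2 | bis[3-(bromomagnesio)phenyl] ether | Br[Mg]c1cccc(Oc2cccc([Mg]Br)c2)c1
F12 | step 1 | (3-bromophenyl)boronic acid | OB(O)c1cccc(Br)c1
A1 | alternative 1 | 3-(oct-7-en-1-yl)cyclobut-2-en-1-one | O=C1CC(CCCCCCC=C)=C1
A2 | alternative 1 | 1-(ethynyloxy)-2,5-dimethoxy-3-(oct-7-en-1-yl)benzene | C#COc1cc(OC)cc(CCCCCCC=C)c1OC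
A3 | alternative 1 | diaryl ether with free ring A phenol and two oct-7-enyl arms | Oc1cc(CCCCCCC=C)cc(c1)Oc1cc(OC)cc(CCCCCCC=C)c1OC
A4 | alternative 2 | racemic 3-chloro-5-[14-(3-hydroxy-2,5-dimethoxyphenyl)tetradecyl]cyclohex-2-en-1-one | O=C1C=C(Cl)CC(C1)CCCCCCCCCCCCCCc1cc(OC)cc(O)c1OC
A5 | alternative 2 | racemic macrocyclic 3-aryloxycyclohex-2-enone | O=C1C=C2CC(C1)CCCCCCCCCCCCCCc1cc(OC)cc(O2)c1OC
A6 | alternative 3 | pentacarbonyl{methoxy[(E)-2-(3-(hexadec-15-yn-1-yl)-5-methoxyphenoxy)vinyl]carbene}chromium | COC(/C=C/Oc1cc(OC)cc(CCCCCCCCCCCCCCC#C)c1)=[Cr].[C-]#[O+].[C-]#[O+].[C-]#[O+].[C-]#[O+].[C-]#[O+]
A7 | alternative 3 | macrocycle with free ring B C6 phenol, ring B C3 methyl ether and ring A methyl ether | COc1cc2cc(c1)Oc1cc(OC)cc(c1O)CCCCCCCCCCCCCC2
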